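The target is the product wanted from this flask, and the isomer of the product grows beside it, so what is asked is how the ratio of the two runs.

| flask | substrate | remark | time |
|---|---|---|---|
| summer | 1.2 M | run made earlier |  |
| midnight | 2.7 M | run made earlier |  |
| flask | 1.8 M |  | 2.0 h |

| run | time / min | isomer of the product / % | target / % | substrate / % |
|---|---|---|---|---|
| summer | 15.0 | 2 | 33 | 44 |
| summer | 30.0 | 4 | 30 | 22 |
| summer | 40.0 | 5 | 26 | 17 |
| summer | 60.0 | 7 | 17 | 7 |
| summer | 80.0 | 8 | 10 | 4 |
| midnight | 6.00 | 1 | 18 | 73 |
| midnight | 20.0 | 4 | 34 | 37 |
| midnight | 30.0 | 6 | 34 | 21 |
| midnight | 50.0 | 7 | 24 | 13 |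
| midnight | 80.0 | 4 | 13 | 8 |

(each reading ± 1.5 percentage points)

- ratio of isomer of the product to target at 25 s
- ratio of isomer of the product to target at 8.0 min
- ratio of isomer of the product to target at 2.0 h
- which of isomer of the product and target there is more of at 2.0 h



If isomer and target both come from the substrate, dividing one rate of making by the other removes the time, and the number that is left can be read in two separate ways.

First way, the earliest readings, midnight then summer:

isomer / target = 1% / 18% = 0.0556, and 2% / 33% = 0.0606

Second way, counting the substrate lost as target made, summer at 60.0 min, then midnight at 30.0 min: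

isomer / substrate lost = 7% / 93.0% = 0.0753, and 6% / 79.0% = 0.0759

This last number, the split, isomer gained per target gained at the start of a run, is a selectivity factor. The two ways agree within the scatter, but the first rests on isomer readings of 1% and 2% against a scatter of 1.5 percentage points, so the second is the one to trust. They part later, when the summer ratio to target reaches 0.412 at 60.0 min, far above the split. The three readings there add up to 31.0% of the charge, so the rest stands in none of the three and the target reading need not hold all the target made, which makes the late ratio to target the one that cheats. The second way is not flat either, giving 0.0357 at 15.0 min, though on that same weak reading of 2%.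

My reckoning therefore puts the flask's ratio near 0.0753 at 25 s and at 8.0 min, a time earlier than the first summer reading.

The forecast differs from this reckoning. It held that “isomer forms mainly from target” and gave 0.005 at 25 s, 0.035 at 8.0 min and 1.1 at 2.0 h, with isomer of the product ahead.

The flask gives 0.0747 at 25 s, against the split of 0.0753 reckoned from the readings, then 0.0897 at 8.0 min and 1.64 at 2.0 h, with isomer of the product ahead at 6.82% against 4.17% of target.

    substrate ⇌ target (K = 4.80, k = 7.70 × 10⁻⁴ s⁻¹)
    substrate ⇌ isomer of the product (K = 2.70, k = 5.70 × 10⁻⁵ s⁻¹)
    target → over-reaction product (k = 6.30 × 10⁻⁴ s⁻¹)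
    substrate ⇌ dormant form (K = 0.900, k = 1.00 × 10⁻⁴ s⁻¹)

The split came out alike from the summer and midnight charges of 1.2 M and 2.7 M, so the neighbouring flask, charged with 0.45 M, a quarter of this flask's substrate, is reckoned at the same 0.0753 early on. That neighbouring flask gives 0.0747 at 25 s, 0.0897 at 8.0 min and 1.64 at 2.0 h.

All runs were computed with constants of no real substance, noise included.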